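**Retrosynthetic overview**
- Target ⇐ pentabenzyl ether by global hydrogenolysis.
- Pentabenzyl ether ⇐ cyclic 2-ethoxy acetal of the upper unit plus an aryltrifluoroborate: the upper B ring is added to a C2 oxocarbenium ion, trans to the 4-aryl group.
- Acetal ⇐ open-chain bis-benzylic alcohol plus ethyl vinyl ether in one operation: ring C of the upper unit by o-quinone methide [4+2], ring C of the lower unit by 6-endo epoxy-arene Friedel–Crafts closure.
- Bis-benzylic alcohol ⇐ aryllithium (resorcinol part) plus a phloroglucinol aldehyde; this makes the interflavan C4–C8 bond. The aldehyde ⇐ Mitsunobu etherification of a salicylaldehyde with a chiral epoxy alcohol.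
- Epoxy alcohol ⇐ Sharpless kinetic resolution of an aryl vinyl carbinol. Ring order: all four benzene rings are bought; both pyran rings close together, late.

Assumption: the aryltrifluoroborate of step 8 is bought, and the (R)-acid of step 7 is taken to give the 4R adduct (its mirror image is used if the sense of induction proves opposite).

**Step 1**
Reactants: 1 2,4,6-trihydroxybenzaldehyde; 2 benzyl bromide (2.05 equiv)
Product: 3 2,4-bis(benzyloxy)-6-hydroxybenzaldehyde
Conditions: K2CO3, DMF, 0 °C to rt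
Reagents that add atoms: none
Why: Williamson ether synthesis in which the 4-OH and one ortho-OH are benzylated while the other ortho-OH, hydrogen-bonded to the formyl group, stays free and later becomes O1 of the lower unit; no stereocentre.

**Step 2**
Reactants: 4 4-(benzyloxy)benzaldehyde; 5 vinylmagnesium bromide
Product: 6 rac-1-[4-(benzyloxy)phenyl]prop-2-en-1-ol
Conditions: THF, 0 °C; then H2O
Reagents that add atoms: none
Why: Grignard 1,2-addition to the aldehyde gives the racemic secondary allylic alcohol.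

**Step 3**
Reactants: 6 rac-1-[4-(benzyloxy)phenyl]prop-2-en-1-ol
Product: 7 (S)-[4-(benzyloxy)phenyl][(2R)-oxiran-2-yl]methanol
Conditions: Ti(OiPr)4 (0.2 equiv), L-(+)-diisopropyl tartrate (0.24 equiv), tert-butyl hydroperoxide (0.6 equiv), 4 Å molecular sieves, CH2Cl2, −20 °C
Reagents that add atoms: tert-butyl hydroperoxide, CC(C)(C)OO
Why: Sharpless kinetic resolution (Katsuki–Sharpless epoxidation): with the L-(+)-tartrate the (R)-carbinol is epoxidised much faster than its enantiomer and erythro-selectively, giving the (1S,2R)-epoxy alcohol in at most 50% yield and fixing the future C3 of the lower unit; unreacted 6 is removed by chromatography.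

**Step 4**
Reactants: 3 2,4-bis(benzyloxy)-6-hydroxybenzaldehyde; 7 (S)-[4-(benzyloxy)phenyl][(2R)-oxiran-2-yl]methanol
Product: 8 2,4-bis(benzyloxy)-6-{(R)-[4-(benzyloxy)phenyl][(2R)-oxiran-2-yl]methoxy}benzaldehyde
Conditions: PPh3, diisopropyl azodicarboxylate, toluene, 0 °C to rt
Reagents that add atoms: none
Why: Mitsunobu etherification in which the acidic salicylaldehyde OH displaces the activated benzylic hydroxyl by SN2 with inversion (S to R), setting the future C2 of the lower unit; the neighbouring epoxide disfavours ionisation of the benzylic centre.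

**Step 5**
Reactants: 9 4-bromobenzene-1,3-diol; 2 benzyl bromide (1.0 equiv)
Product: 10 5-(benzyloxy)-2-bromophenol
Conditions: K2CO3, acetone, rt
Reagents that add atoms: none
Why: Williamson mono-etherification expected mainly at the hydroxyl para to bromine, which is less hindered and gives the more nucleophilic phenoxide; the regioisomer and bis-ether are removed by chromatography.

**Step 6**
Reactants: 10 5-(benzyloxy)-2-bromophenol; 8 2,4-bis(benzyloxy)-6-{(R)-[4-(benzyloxy)phenyl][(2R)-oxiran-2-yl]methoxy}benzaldehyde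
Product: 12 [2,4-bis(benzyloxy)-6-{(R)-[4-(benzyloxy)phenyl][(2R)-oxiran-2-yl]methoxy}phenyl][4-(benzyloxy)-2-hydroxyphenyl]methanol (both carbinol epimers), via dilithiated phenolate 11 (not isolated)
Conditions: n-BuLi (2.1 equiv), Et2O, −78 to 0 °C; then 8, THF, −78 °C; then H2O
Reagents that add atoms: none
Why: O-deprotonation then bromine–lithium exchange gives the aryllithium, which adds 1,2 to the aldehyde faster than it opens the epoxide at −78 °C (organolithium addition) and forms the future interflavan C4–C8 bond; the carbinol centre is lost again in step 7.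

**Step 7**
Reactants: 12 [2,4-bis(benzyloxy)-6-{(R)-[4-(benzyloxy)phenyl][(2R)-oxiran-2-yl]methoxy}phenyl][4-(benzyloxy)-2-hydroxyphenyl]methanol; 13 ethyl vinyl ether (1.3 equiv)
Product: 16 (2R,3R)-5,7-bis(benzyloxy)-2-[4-(benzyloxy)phenyl]-8-[(4R)-7-(benzyloxy)-2-ethoxychroman-4-yl]chroman-3-ol (both acetal epimers), via o-quinone methide 14 (not isolated), via epoxide-bearing cycloadduct 15 (not isolated)
Conditions: (R)-3,3'-bis(2,4,6-triisopropylphenyl)-1,1'-bi-2-naphthol N-(trifluoromethylsulfonyl)phosphoramide (10 mol %), 4 Å molecular sieves, CH2Cl2, −40 °C, then 25 °C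
Reagents that add atoms: none
Why: Proposed new method: the chiral Brønsted acid dehydrates the bis-benzylic alcohol to an o-quinone methide that stays hydrogen-bonded to the chiral anion, so the vinyl ether adds to one face in an inverse-demand hetero-Diels–Alder reaction that closes ring C of the upper unit and sets C4 (R), only the resorcinol oxygen being free to close because every oxygen of the central ring is alkylated; on warming the same acid activates the terminal epoxide for 6-endo Friedel–Crafts attack by the trioxygenated ring (ortho to the ether oxygen, para to OBn), closing ring C of the lower unit with C2 and C3 carried over unchanged from 8; the closest known reactions are chiral phosphoric-acid-type [4+2] cycloadditions of in situ o-quinone methides with styrenes and enamides, and acid- or fluoroalcohol-promoted cyclisations of aryl glycidyl ethers to chroman-3-ols.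

**Step 8**
Reactants: 16 (2R,3R)-5,7-bis(benzyloxy)-2-[4-(benzyloxy)phenyl]-8-[(4R)-7-(benzyloxy)-2-ethoxychroman-4-yl]chroman-3-ol; 17 potassium [4-(benzyloxy)phenyl]trifluoroborate (2.5 equiv)
Product: 19 (2R,3R)-5,7-bis(benzyloxy)-2-[4-(benzyloxy)phenyl]-8-{(2S,4R)-7-(benzyloxy)-2-[4-(benzyloxy)phenyl]chroman-4-yl}chroman-3-ol, via aryldifluoroborane 18 (not isolated)
Conditions: BF3·OEt2 (3 equiv), CH2Cl2/MeCN, −40 to −10 °C; then H2O
Reagents that add atoms: none
Why: BF3-mediated coupling of a cyclic O,O-acetal with an organotrifluoroborate: the aryldifluoroborane ionises the exocyclic C2–OEt bond and passes its aryl group to the cyclic oxocarbenium ion on the face opposite the pseudo-axial 4-aryl group (no 1,3-diaxial clash), which gives the 2,4-trans (2S,4R) unit; the free 3-OH only consumes extra reagent.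

**Step 9**
Reactants: 19 (2R,3R)-5,7-bis(benzyloxy)-2-[4-(benzyloxy)phenyl]-8-{(2S,4R)-7-(benzyloxy)-2-[4-(benzyloxy)phenyl]chroman-4-yl}chroman-3-ol
Product: 20 (2R,3R)-8-[(2S,4R)-7-hydroxy-2-(4-hydroxyphenyl)chroman-4-yl]-2-(4-hydroxyphenyl)chroman-3,5,7-triol
Conditions: H2 (1 atm), Pd(OH)2 on carbon, THF/MeOH, rt
Reagents that add atoms: none
Why: Hydrogenolysis of the five benzyl ethers; the ring C2–O bonds and the C4–C8 bond survive these mild conditions and no stereocentre is touched.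

**Compound list**
1 | 2,4,6-trihydroxybenzaldehyde | O=Cc1c(O)cc(O)cc1O | starting material
2 | benzyl bromide | BrCc1ccccc1 | starting material
3 | 2,4-bis(benzyloxy)-6-hydroxybenzaldehyde | O=Cc1c(O)cc(OCc2ccccc2)cc1OCc1ccccc1 | intermediate
4 | 4-(benzyloxy)benzaldehyde | O=Cc1ccc(OCc2ccccc2)cc1 | starting material
5 | vinylmagnesium bromide | C=C[Mg]Br | starting material
6 | rac-1-[4-(benzyloxy)phenyl]prop-2-en-1-ol | OC(C=C)c1ccc(OCc2ccccc2)cc1 | intermediate
7 | (S)-[4-(benzyloxy)phenyl][(2R)-oxiran-2-yl]methanol | O[C@@H](c1ccc(OCc2ccccc2)cc1)[C@H]1CO1 | intermediate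
8 | 2,4-bis(benzyloxy)-6-{(R)-[4-(benzyloxy)phenyl][(2R)-oxiran-2-yl]methoxy}benzaldehyde | O=Cc1c(O[C@H](c2ccc(OCc3ccccc3)cc2)[C@H]2CO2)cc(OCc2ccccc2)cc1OCc1ccccc1 | intermediate
9 | 4-bromobenzene-1,3-diol | Oc1ccc(Br)c(O)c1 | starting material
10 | 5-(benzyloxy)-2-bromophenol | Oc1cc(OCc2ccccc2)ccc1Br | intermediate
11 | lithium 5-(benzyloxy)-2-lithiophenolate | [Li]Oc1cc(OCc2ccccc2)ccc1[Li] | intermediate (not isolated)
12 | [2,4-bis(benzyloxy)-6-{(R)-[4-(benzyloxy)phenyl][(2R)-oxiran-2-yl]methoxy}phenyl][4-(benzyloxy)-2-hydroxyphenyl]methanol, both carbinol epimers | OC(c1ccc(OCc2ccccc2)cc1O)c1c(O[C@H](c2ccc(OCc3ccccc3)cc2)[C@H]2CO2)cc(OCc2ccccc2)cc1OCc1ccccc1 | intermediate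
13 | ethyl vinyl ether | C=COCC | starting material
14 | o-quinone methide from 12: 3-(benzyloxy)-6-[aryl-methylidene]cyclohexa-2,4-dien-1-one, aryl = 2,4-bis(benzyloxy)-6-{(R)-[4-(benzyloxy)phenyl][(2R)-oxiran-2-yl]methoxy}phenyl | O=C1C=C(OCc2ccccc2)C=CC1=Cc1c(O[C@H](c2ccc(OCc3ccccc3)cc2)[C@H]2CO2)cc(OCc2ccccc2)cc1OCc1ccccc1 | intermediate (not isolated)
15 | (4R)-7-(benzyloxy)-4-[2,4-bis(benzyloxy)-6-{(R)-[4-(benzyloxy)phenyl][(2R)-oxiran-2-yl]methoxy}phenyl]-2-ethoxychromane | CCOC1C[C@@H](c2c(O[C@H](c3ccc(OCc4ccccc4)cc3)[C@H]3CO3)cc(OCc3ccccc3)cc2OCc2ccccc2)c2ccc(OCc3ccccc3)cc2O1 | intermediate (not isolated)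
16 | (2R,3R)-5,7-bis(benzyloxy)-2-[4-(benzyloxy)phenyl]-8-[(4R)-7-(benzyloxy)-2-ethoxychroman-4-yl]chroman-3-ol, both acetal epimers | CCOC1C[C@@H](c2c(OCc3ccccc3)cc(OCc3ccccc3)c3c2O[C@H](c2ccc(OCc4ccccc4)cc2)[C@H](O)C3)c2ccc(OCc3ccccc3)cc2O1 | intermediate
17 | potassium [4-(benzyloxy)phenyl]trifluoroborate | [K+].F[B-](F)(F)c1ccc(OCc2ccccc2)cc1 | starting material
18 | [4-(benzyloxy)phenyl]difluoroborane | FB(F)c1ccc(OCc2ccccc2)cc1 | intermediate (not isolated)
19 | (2R,3R)-5,7-bis(benzyloxy)-2-[4-(benzyloxy)phenyl]-8-{(2S,4R)-7-(benzyloxy)-2-[4-(benzyloxy)phenyl]chroman-4-yl}chroman-3-ol | O(Cc1ccccc1)c1ccc([C@@H]2C[C@@H](c3c(OCc4ccccc4)cc(OCc4ccccc4)c4c3O[C@H](c3ccc(OCc5ccccc5)cc3)[C@H](O)C4)c3ccc(OCc4ccccc4)cc3O2)cc1 | intermediate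
20 | (2R,3R)-8-[(2S,4R)-7-hydroxy-2-(4-hydroxyphenyl)chroman-4-yl]-2-(4-hydroxyphenyl)chroman-3,5,7-triol | Oc1ccc([C@@H]2C[C@@H](c3c(O)cc(O)c4c3O[C@H](c3ccc(O)cc3)[C@H](O)C4)c3ccc(O)cc3O2)cc1 | target

**Step count and risks**
Total steps: 9. Longest linear sequence: 7 (steps 2, 3, 4, 6, 7, 8, 9 from compound 4).

Most likely to fail, in order:

Step 7 (double annulation). The risks are poor facial control at C4 by the chiral acid, a sluggish epoxy-arene closure with so weak an activator, and aryl migration or loss of the benzylic ether side chain. The fallback sets out from 12 and closes the two rings one at a time without catalyst control. The [4+2] reaction with 13 under achiral diphenyl hydrogen phosphate at −40 °C gives 15 together with the (4S)-epimer of 15 F1. In a separate operation the mixture is cyclised in 1,1,1,3,3,3-hexafluoropropan-2-ol at rt to 16 and the (4S)-epimer of 16 F2. These diastereomers are separated by chromatography, and the route is rejoined at 16.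

Step 8 (C2 arylation). The risks are ring-opening through the endocyclic C–O bond, interference by the free 3-OH, and acid epimerisation at C2 of the product. The fallback sets out from 16 and builds the C2–O bond by substitution instead. Mild aqueous acid hydrolysis of the acetal gives the lactol (2R,3R)-5,7-bis(benzyloxy)-2-[4-(benzyloxy)phenyl]-8-[(4R)-7-(benzyloxy)-2-hydroxychroman-4-yl]chroman-3-ol F7. Excess [4-(benzyloxy)phenyl]magnesium bromide (bought as a THF solution) adds to its open hydroxy-aldehyde form and gives the carbinol-epimeric triol 1-[4-(benzyloxy)phenyl]-3-[4-(benzyloxy)-2-hydroxyphenyl]-3-(lower-unit aryl)propan-1-ol F8. Mitsunobu ring closure (PPh3, diisopropyl azodicarboxylate; the phenol attacks the benzylic carbinol) gives 19 and the (2R,4R)-epimer of 19 F9, which is removed by chromatography. The route is rejoined at 19.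

Step 4 (Mitsunobu on the chelated, hindered phenol 3). The risks are low conversion and partial ionisation of the p-alkoxybenzylic centre. The fallback sets out from 7 and uses the unhindered, commercial 3,5-bis(benzyloxy)phenol, moving the interflavan bond formation after the lower ring closure. Mitsunobu coupling gives 1,3-bis(benzyloxy)-5-{(R)-[4-(benzyloxy)phenyl][(2R)-oxiran-2-yl]methoxy}benzene F3. Cyclisation in 1,1,1,3,3,3-hexafluoropropan-2-ol gives (2R,3R)-5,7-bis(benzyloxy)-2-[4-(benzyloxy)phenyl]chroman-3-ol F4. N-Bromosuccinimide at −78 °C brominates C8 to give (2R,3R)-5,7-bis(benzyloxy)-2-[4-(benzyloxy)phenyl]-8-bromochroman-3-ol F5. n-BuLi (2.2 equiv) followed by the lithium phenoxide of commercial 4-(benzyloxy)-2-hydroxybenzaldehyde gives (2R,3R)-5,7-bis(benzyloxy)-2-[4-(benzyloxy)phenyl]-8-{[4-(benzyloxy)-2-hydroxyphenyl](hydroxy)methyl}chroman-3-ol F6. Its [4+2] reaction with 13 under the chiral acid of step 7 rejoins the route at 16.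

**Further compounds**
F1 | step 7 | (4S)-7-(benzyloxy)-4-[2,4-bis(benzyloxy)-6-{(R)-[4-(benzyloxy)phenyl][(2R)-oxiran-2-yl]methoxy}phenyl]-2-ethoxychromane | CCOC1C[C@H](c2c(O[C@H](c3ccc(OCc4ccccc4)cc3)[C@H]3CO3)cc(OCc3ccccc3)cc2OCc2ccccc2)c2ccc(OCc3ccccc3)cc2O1
F2 | step 7 | (2R,3R)-5,7-bis(benzyloxy)-2-[4-(benzyloxy)phenyl]-8-[(4S)-7-(benzyloxy)-2-ethoxychroman-4-yl]chroman-3-ol | CCOC1C[C@H](c2c(OCc3ccccc3)cc(OCc3ccccc3)c3c2O[C@H](c2ccc(OCc4ccccc4)cc2)[C@H](O)C3)c2ccc(OCc3ccccc3)cc2O1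
F3 | step 4 | 1,3-bis(benzyloxy)-5-{(R)-[4-(benzyloxy)phenyl][(2R)-oxiran-2-yl]methoxy}benzene | c1(O[C@H](c2ccc(OCc3ccccc3)cc2)[C@H]2CO2)cc(OCc2ccccc2)cc(OCc2ccccc2)c1
F4 | step 4 | (2R,3R)-5,7-bis(benzyloxy)-2-[4-(benzyloxy)phenyl]chroman-3-ol | c1c(OCc3ccccc3)cc(OCc3ccccc3)c2c1O[C@H](c1ccc(OCc3ccccc3)cc1)[C@H](O)C2
F5 | step 4 | (2R,3R)-5,7-bis(benzyloxy)-2-[4-(benzyloxy)phenyl]-8-bromochroman-3-ol | Brc1c(OCc3ccccc3)cc(OCc3ccccc3)c2c1O[C@H](c1ccc(OCc3ccccc3)cc1)[C@H](O)C2
F6 | step 4 | (2R,3R)-5,7-bis(benzyloxy)-2-[4-(benzyloxy)phenyl]-8-{[4-(benzyloxy)-2-hydroxyphenyl](hydroxy)methyl}chroman-3-ol | OC(c1ccc(OCc2ccccc2)cc1O)c1c(OCc2ccccc2)cc(OCc2ccccc2)c2c1O[C@H](c1ccc(OCc3ccccc3)cc1)[C@H](O)C2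
F7 | step 8 | (2R,3R)-5,7-bis(benzyloxy)-2-[4-(benzyloxy)phenyl]-8-[(4R)-7-(benzyloxy)-2-hydroxychroman-4-yl]chroman-3-ol | OC1C[C@@H](c2c(OCc3ccccc3)cc(OCc3ccccc3)c3c2O[C@H](c2ccc(OCc4ccccc4)cc2)[C@H](O)C3)c2ccc(OCc3ccccc3)cc2O1
F8 | step 8 | (2R,3R)-5,7-bis(benzyloxy)-2-[4-(benzyloxy)phenyl]-8-{(1R)-1-[4-(benzyloxy)-2-hydroxyphenyl]-3-[4-(benzyloxy)phenyl]-3-hydroxypropyl}chroman-3-ol, both carbinol epimers | OC(c1ccc(OCc2ccccc2)cc1)C[C@@H](c1c(OCc2ccccc2)cc(OCc2ccccc2)c2c1O[C@H](c1ccc(OCc3ccccc3)cc1)[C@H](O)C2)c1ccc(OCc2ccccc2)cc1O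
F9 | step 8 | (2R,3R)-5,7-bis(benzyloxy)-2-[4-(benzyloxy)phenyl]-8-{(2R,4R)-7-(benzyloxy)-2-[4-(benzyloxy)phenyl]chroman-4-yl}chroman-3-ol | O(Cc1ccccc1)c1ccc([C@H]2C[C@@H](c3c(OCc4ccccc4)cc(OCc4ccccc4)c4c3O[C@H](c3ccc(OCc5ccccc5)cc3)[C@H](O)C4)c3ccc(OCc4ccccc4)cc3O2)cc1
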